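## Plan

- **Cuts.** The target is opened first at C10–C11 and then at C19–C20. C10 is a tertiary carbinol carbon inside the seven-membered ring D and its ring neighbour C11 is a bare CH2, so this bond can come from a C10 ketone and a C11 aldehyde by ketyl pinacol coupling, with the surplus C11 hydroxyl removed afterwards.
- **Fragments.** This leaves a rings A–C ketone (14) and a ring E aldehyde (24), joined by a kinetic aldol at C20.
- **Ring order.** Ring A (enone 6) receives ring B and then ring C by two conjugate-addition–annulation cycles, and a third cuprate addition sets the C8 methyl. Ring E comes from a radical epoxy-olefin cyclization. Ring D closes last.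
- **Stereochemistry.** C1 comes from a CBS reduction and C5 from axial enolate alkylation trans to the C1 methoxy group. C4 and C8 come from axial cuprate additions (cis ring fusions), and C22 is set by equilibration. C15 comes from a Shi epoxidation, C13 from the chair cyclization and C18 from equatorial methylation. C20 comes from the aldol (equatorial, epimerizable) and C10 from the pinacol step. C19 and C11 are erased later.

Key step: step 19

Assumption: ring carbons are numbered C1–C23 in the order of the target SMILES (ring A C1–C5/C23, B C4–C8/C22, C C8–C10/C20–C22, D C10–C13/C18–C20, E C13–C18); the aldol adduct is drawn as the anti C19 epimer, and either C19 epimer would serve because C19 ends as the ketone.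

## Route

### Rings A–C ketone (steps 1–8)

Step 1
Reactants: 1 4-methoxy-2-methylphenol
Product: 2 4,4-dimethoxy-2-methylcyclohexa-2,5-dien-1-one
Conditions: PhI(OAc)2, MeOH, 0 °C
Reagents that add atoms: methanol, CO
Why: Oxidative dearomatization of a para-methoxyphenol in methanol gives the quinone monoketal, which places the two oxygen functions of ring A 1,4 to each other with the methyl group next to the free carbonyl.

Step 2
Reactants: 2 4,4-dimethoxy-2-methylcyclohexa-2,5-dien-1-one
Product: 3 4,4-dimethoxy-2-methylcyclohex-2-en-1-one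
Conditions: H2 (1 atm), RhCl(PPh3)3 (5 mol %), benzene, rt
Reagents that add atoms: none
Why: Homogeneous hydrogenation with RhCl(PPh3)3 saturates the unsubstituted cis-disubstituted C=C far faster than the methyl-bearing trisubstituted one, so only the 2-methyl enone remains.

Step 3
Reactants: 3 4,4-dimethoxy-2-methylcyclohex-2-en-1-one
Product: 4 (S)-4,4-dimethoxy-2-methylcyclohex-2-en-1-ol
Conditions: (R)-Me-CBS oxazaborolidine (10 mol %), BH3·SMe2, THF, −20 °C
Reagents that add atoms: none
Why: CBS reduction treats the 2-methylvinyl side as the large group and the CH2 side as the small one, so the (R)-catalyst should deliver hydride to give the (S)-carbinol, which becomes C1.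

Step 4
Reactants: 4 (S)-4,4-dimethoxy-2-methylcyclohex-2-en-1-ol
Product: 5 (S)-3,3,6-trimethoxy-1-methylcyclohex-1-ene
Conditions: MeI, Ag2O, MeCN, 40 °C
Reagents that add atoms: iodomethane, CI
Why: Silver-oxide-mediated Williamson methylation is neutral, so the allylic alcohol is etherified without touching the acid-labile ketal or the stereocentre.

Step 5
Reactants: 5 (S)-3,3,6-trimethoxy-1-methylcyclohex-1-ene
Product: 6 (S)-4-methoxy-3-methylcyclohex-2-en-1-one
Conditions: 1 M HCl, THF, 0 °C
Reagents that add atoms: water, O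
Why: Mild acid hydrolysis of the dimethyl ketal releases the enone, while the secondary methyl ether survives because its ionization would place a cation next to the new carbonyl system.

Step 6
Reactants: 6 (S)-4-methoxy-3-methylcyclohex-2-en-1-one
Product: 9 (4aS,6S)-6-methoxy-5,5-dimethyl-4,4a,5,6,7,8-hexahydronaphthalen-2(3H)-one, via lithium enolate 7 (not isolated), via silyl diketone 8 (not isolated)
Conditions: MeLi, CuI, Et2O, 0 °C; add 6, −78→0 °C; 3-(trimethylsilyl)but-3-en-2-one, −78→0 °C; NaOMe, MeOH, 0 °C→rt; aq. NH4Cl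
Reagents that add atoms: lithium dimethylcuprate, [Li+].C[Cu-]C; 3-(trimethylsilyl)but-3-en-2-one, CC(=O)C(=C)[Si](C)(C)C
Why: Conjugate addition makes the C23 gem-dimethyl group and a regiodefined C4/C5 enolate, which adds to the α-silyl vinyl ketone axially on the half-chair with equatorial methoxy so that C6 ends trans to the methoxy group (C5–H syn to it), after which methoxide removes silicon and closes ring B by aldol condensation (Robinson annulation run as conjugate addition–annulation).

Step 7
Reactants: 9 (4aS,6S)-6-methoxy-5,5-dimethyl-4,4a,5,6,7,8-hexahydronaphthalen-2(3H)-one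
Product: 12 tricyclic enone (rings A–C; C10 ketone and C9=C8), via lithium enolate 10 (not isolated), via silyl diketone 11 (not isolated)
Conditions: MeLi, CuI, Et2O, 0 °C; add 9, −20→0 °C; 3-(trimethylsilyl)but-3-en-2-one, −78→0 °C; NaOMe, MeOH, 60 °C; aq. NH4Cl
Reagents that add atoms: lithium dimethylcuprate, [Li+].C[Cu-]C; 3-(trimethylsilyl)but-3-en-2-one, CC(=O)C(=C)[Si](C)(C)C
Why: A second conjugate addition–annulation puts the methyl on C4 by axial attack, cis to C5–H as is usual for ring-fusion enones; the C8/C22 enolate is captured at C22, and C22 (first α, then γ to a carbonyl) equilibrates under the methoxide closure of ring C to the isomer with H syn to the C4 methyl, which avoids an axial C23 on ring B.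

Step 8
Reactants: 12 tricyclic enone (rings A–C; C10 ketone and C9=C8)
Product: 14 rings A–C ketone (1S,4R,5S,8S,22R), via silyl enol ether 13 (not isolated)
Conditions: MeLi, CuI, Et2O, 0 °C; add 12, TMSCl, −78→0 °C; 1 M HCl
Reagents that add atoms: lithium dimethylcuprate, [Li+].C[Cu-]C
Why: The silyl-chloride-accelerated cuprate addition should bring the methyl to C8 axially on ring C from the convex β-face, cis to C22–H, because the α-face is shielded by the axial C3 methylene of ring A; acid work-up returns the C10 ketone.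

### Ring E aldehyde (steps 9–15)

Step 9
Reactants: 15 geranyl acetate
Product: 16 (E)-5-[(2R)-3,3-dimethyloxiran-2-yl]-3-methylpent-2-en-1-yl acetate
Conditions: D-fructose-derived ketone catalyst (30 mol %), Oxone (KHSO5), K2CO3, Bu4NHSO4, MeCN/CH2(OMe)2/aq. buffer pH 10.5, 0 °C
Reagents that add atoms: Oxone (potassium peroxymonosulfate), [K+].[O-]S(=O)(=O)OO
Why: Shi epoxidation attacks the electron-rich terminal trisubstituted alkene, the other being deactivated by the allylic acetate, and the D-fructose-derived dioxirane should give the (R)-epoxide that becomes C15.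

Step 10
Reactants: 16 (E)-5-[(2R)-3,3-dimethyloxiran-2-yl]-3-methylpent-2-en-1-yl acetate
Product: 17 (R)-2,2-dimethyl-3-[(E)-3-methylhepta-3,6-dien-1-yl]oxirane
Conditions: tributyl(vinyl)stannane, Pd2(dba)3 (2.5 mol %), LiCl, DMF, rt
Reagents that add atoms: tributyl(vinyl)stannane, C=C[Sn](CCCC)(CCCC)CCCC
Why: Stille coupling of the allylic acetate through its π-allyl complex of palladium joins the vinyl group at the primary terminus with the E-alkene kept, which installs C12, C11 and one sacrificial carbon as an allyl group and leaves the isolated epoxide untouched.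

Step 11
Reactants: 17 (R)-2,2-dimethyl-3-[(E)-3-methylhepta-3,6-dien-1-yl]oxirane
Product: 18 (1R,3S)-3-allyl-2,2-dimethyl-4-methylenecyclohexan-1-ol
Conditions: Cp2TiCl2, Zn dust, THF, rt (forms Cp2TiCl); then 1 M HCl
Reagents that add atoms: none
Why: Cp2TiCl (trivalent titanium) opens the epoxide to the tertiary C14 radical, which cyclizes 6-endo through a chair with the C15 oxygen and the C13 allyl group both equatorial (cis), and the tertiary C18 radical is trapped by a second Cp2TiCl and loses a β-hydrogen to give the exocyclic alkene (titanocene-mediated reductive epoxide opening–radical cyclization).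

Step 12
Reactants: 18 (1R,3S)-3-allyl-2,2-dimethyl-4-methylenecyclohexan-1-ol
Product: 20 benzyl ether of 18, via sodium alkoxide 19 (not isolated)
Conditions: NaH, THF/DMF, 0 °C; BnBr, Bu4NI (cat.), rt
Reagents that add atoms: benzyl bromide, BrCc1ccccc1
Why: Williamson etherification protects the C15 hydroxyl as a benzyl ether, which withstands every later step and is removed last by hydrogenolysis.

Step 13
Reactants: 20 benzyl ether of 18
Product: 21 (4R,6R)-4-allyl-6-(benzyloxy)-5,5-dimethyl-1-oxaspiro[2.5]octane (both spiro epimers)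
Conditions: mCPBA (1.0 equiv), CH2Cl2, 0 °C
Reagents that add atoms: mCPBA, OOC(=O)c1cccc(Cl)c1
Why: Prilezhaev epoxidation selects the more nucleophilic 1,1-disubstituted exocyclic alkene over the monosubstituted vinyl group, and the configuration at the spiro carbon does not matter.

Step 14
Reactants: 21 (4R,6R)-4-allyl-6-(benzyloxy)-5,5-dimethyl-1-oxaspiro[2.5]octane
Product: 22 (2S,4R)-2-allyl-4-(benzyloxy)-3,3-dimethylcyclohexane-1-carbaldehyde (C1 epimers)
Conditions: BF3·OEt2 (10 mol %), CH2Cl2, −78 °C
Reagents that add atoms: none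
Why: Meinwald rearrangement opens the epoxide at the tertiary C18 and a hydride shift gives the aldehyde, whose carbon is C19; C18 is epimerizable here and is fixed in the next step.

Step 15
Reactants: 22 (2S,4R)-2-allyl-4-(benzyloxy)-3,3-dimethylcyclohexane-1-carbaldehyde
Product: 24 (1S,2R,4R)-2-allyl-4-(benzyloxy)-1,3,3-trimethylcyclohexane-1-carbaldehyde, via potassium enolate 23 (not isolated)
Conditions: KOtBu, THF, 0 °C; MeI
Reagents that add atoms: iodomethane, CI
Why: C-methylation of the exocyclic aldehyde enolate should occur equatorially because the axial approach to C18 is 1,3-diaxial to the axial C14 methyl, which leaves the formyl group axial and cis to the C13 allyl group and creates the quaternary C18.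

### Fragment union and ring D (steps 16–24)

Step 16
Reactants: 14 rings A–C ketone; 24 (1S,2R,4R)-2-allyl-4-(benzyloxy)-1,3,3-trimethylcyclohexane-1-carbaldehyde
Product: 26 C19–C20 aldol adduct (20S,19R), via lithium enolate 25 (not isolated)
Conditions: LDA, THF, −78 °C; add 24, −78 °C; aq. NH4Cl
Reagents that add atoms: none
Why: Kinetic deprotonation takes place at C20 rather than at the neopentyl C9, and the directed aldol addition to the non-enolizable aldehyde should proceed through a closed chair transition state (anti) from the convex β-face, away from the axial C22–C4 bond, which places the new substituent equatorial at C20, the arrangement also favoured on equilibration next to the ketone.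

Step 17
Reactants: 26 C19–C20 aldol adduct
Product: 27 C19 tert-butyldimethylsilyl ether of 26
Conditions: TBSOTf, 2,6-lutidine, CH2Cl2, −78→0 °C
Reagents that add atoms: tert-butyldimethylsilyl triflate, CC(C)(C)[Si](C)(C)OS(=O)(=O)C(F)(F)F
Why: The silyl triflate silylates even this hindered carbinol, which blocks retro-aldol cleavage and keeps C19–OH apart from the hydroxyl groups made in the key step.

Step 18
Reactants: 27 C19 tert-butyldimethylsilyl ether of 26
Product: 28 seco-D keto aldehyde (C10 ketone, C11 aldehyde on a CH2 at C13)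
Conditions: O3, CH2Cl2/MeOH, −78 °C; Me2S
Reagents that add atoms: ozone, [O-][O+]=O
Why: Ozonolysis of the only alkene removes the terminal carbon of the allyl group and leaves the two-carbon CH2–CHO arm on C13, the length needed for a seven-membered ring D.

Step 19
Reactants: 28 seco-D keto aldehyde
Product: 29 pentacyclic (10S,11R)-C10,C11-diol
Conditions: SmI2 (3 equiv), t-BuOH (2 equiv), THF (0.005 M), −78 °C→rt
Reagents that add atoms: none
Why: SmI2 transfers one electron to the more easily reduced C11 aldehyde, the ketyl radical adds to the samarium-bound C10 ketone carbonyl, and a second electron and protonation give the diol; the closest known reaction type is the intramolecular ketone–aldehyde pinacol coupling with SmI2. Ring D closes as a seven-membered ring by 7-exo-trig attack of the C11 radical on the C10 carbonyl carbon, with four of its atoms (C13, C18, C19, C20) already held by rings E and C and the cis arms on C13 and C18 pointing the aldehyde at C10. At C10 the new C–C bond forms equatorially because the axial β-position is 1,3-diaxial to the C8 methyl, which leaves the hydroxyl axial and syn to that methyl and makes the C/D fusion trans with C19 and C11 both equatorial on ring C. At C11 the hydroxyl ends cis to the C10 hydroxyl because both oxygens sit on the same trivalent samarium when the bond forms, and this centre is removed later. The step needs reduction of the aldehyde before the hindered ketone and ring closure faster than hydrogen abstraction or dimerization, which the lower reduction potential of the aldehyde, high dilution and the preorganized ring E secure; the C19 silyloxy group is not on the carbon next to the ketyl and so is not expelled.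

Step 20
Reactants: 29 pentacyclic (10S,11R)-C10,C11-diol
Product: 31 C11 O-(S-methyl) xanthate, via sodium xanthate 30 (not isolated)
Conditions: NaHMDS (1.05 equiv), CS2, THF, −78 °C; MeI, −78→0 °C
Reagents that add atoms: carbon disulfide, S=C=S; iodomethane, CI
Why: The less hindered secondary C11 alkoxide adds to CS2 while the axial tertiary C10 hydroxyl, 1,3-diaxial to the C8 methyl, stays free; the anionic dithiocarbonate is no acylating agent and is S-methylated once no free base remains (xanthate formation for Barton–McCombie deoxygenation).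

Step 21
Reactants: 31 C11 O-(S-methyl) xanthate
Product: 32 C11-deoxy pentacycle (C10–OH, C19–OTBS, C15–OBn)
Conditions: Bu3SnH, AIBN (cat.), toluene, 110 °C
Reagents that add atoms: none
Why: Barton–McCombie deoxygenation cleaves the secondary C11–O bond through the stannyl-adduct radical, and the resulting C11 radical takes hydrogen from the tin hydride without disturbing the neighbouring tertiary alcohol.

Step 22
Reactants: 32 C11-deoxy pentacycle
Product: 33 C19 alcohol
Conditions: TBAF, THF, 50 °C; aq. NH4Cl
Reagents that add atoms: none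
Why: Fluoride removes the silyl ether and leaves the benzyl ether, the methyl ether and the tertiary alcohol in place.

Step 23
Reactants: 33 C19 alcohol
Product: 34 C15 benzyl ether of the target
Conditions: DMP (1,1,1-triacetoxy-1,1-dihydro-1,2-benziodoxol-3(1H)-one), CH2Cl2, rt
Reagents that add atoms: none
Why: Dess–Martin oxidation converts the only secondary alcohol into the C19 ketone under non-basic conditions, so the tertiary β-hydroxy ketone neither fragments by retro-aldol reaction nor epimerizes at C20.

Step 24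
Reactants: 34 C15 benzyl ether of the target
Product: 35 CNP0259231.1
Conditions: H2 (1 atm), Pd/C (10 %), EtOAc, rt
Reagents that add atoms: none
Why: Hydrogenolysis of the benzyl ether frees the C15 hydroxyl under neutral conditions that leave every stereocentre and the other oxygen functions unchanged.

## Compound list

1 | 4-methoxy-2-methylphenol | COc1ccc(O)c(C)c1 | starting material
2 | 4,4-dimethoxy-2-methylcyclohexa-2,5-dien-1-one | COC1(OC)C=CC(=O)C(C)=C1 | intermediate
3 | 4,4-dimethoxy-2-methylcyclohex-2-en-1-one | COC1(OC)CCC(=O)C(C)=C1 | intermediate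
4 | (S)-4,4-dimethoxy-2-methylcyclohex-2-en-1-ol | O[C@H]1CCC(OC)(OC)C=C1C | intermediate
5 | (S)-3,3,6-trimethoxy-1-methylcyclohex-1-ene | CO[C@H]1CCC(OC)(OC)C=C1C | intermediate
6 | (S)-4-methoxy-3-methylcyclohex-2-en-1-one (ring A enone) | CO[C@H]1CCC(=O)C=C1C | intermediate
7 | lithium (S)-4-methoxy-3,3-dimethylcyclohex-1-en-1-olate | CO[C@H]1CCC(O[Li])=CC1(C)C | intermediate
8 | (2R,4S)-4-methoxy-3,3-dimethyl-2-[3-oxo-2-(trimethylsilyl)butyl]cyclohexan-1-one (silyl-bearing carbon unassigned) | CO[C@H]1CCC(=O)[C@H](CC(C(C)=O)[Si](C)(C)C)C1(C)C | intermediate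
9 | (4aS,6S)-6-methoxy-5,5-dimethyl-4,4a,5,6,7,8-hexahydronaphthalen-2(3H)-one (rings A/B; C8 ketone, C22=C4; C5–H syn to OMe) | CO[C@H]1CCC2=CC(=O)CC[C@@H]2C1(C)C | intermediate
10 | lithium enolate of the cis-fused C4-methyl decalone (C8–OLi, C8=C22) | CO[C@H]1CC[C@@]2(C)[C@H](CCC(O[Li])=C2)C1(C)C | intermediate
11 | cis-fused C8 ketone bearing the 3-oxo-2-(trimethylsilyl)butyl group on C22 (C22 and silyl-bearing carbon unassigned) | CO[C@H]1CC[C@@]2(C)[C@H](CCC(=O)C2CC(C(C)=O)[Si](C)(C)C)C1(C)C | intermediate
12 | tricyclic enone, rings A–C (C10 ketone, C9=C8; 1S,4R,5S,22R; C1–OMe, C4–Me, C5–H and C22–H on one face) | CO[C@H]1CC[C@@]2(C)[C@H](CCC3=CC(=O)CC[C@H]32)C1(C)C | intermediate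
13 | trimethylsilyl enol ether of 14 (C10–OSiMe3, C9=C10) | CO[C@H]1CC[C@@]2(C)[C@H](CC[C@@]3(C)C=C(O[Si](C)(C)C)CC[C@H]32)C1(C)C | intermediate
14 | rings A–C ketone (C10 ketone; 1S,4R,5S,8S,22R; cis-syn-cis, both angular methyls and both ring-fusion hydrogens on the methoxy face) | CO[C@H]1CC[C@@]2(C)[C@H](CC[C@@]3(C)CC(=O)CC[C@H]32)C1(C)C | intermediate
15 | geranyl acetate | CC(C)=CCC/C(C)=C/COC(C)=O | starting material
16 | (E)-5-[(2R)-3,3-dimethyloxiran-2-yl]-3-methylpent-2-en-1-yl acetate | CC1(C)O[C@@H]1CC/C(C)=C/COC(C)=O | intermediate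
17 | (R)-2,2-dimethyl-3-[(E)-3-methylhepta-3,6-dien-1-yl]oxirane | CC1(C)O[C@@H]1CC/C(C)=C/CC=C | intermediate
18 | (1R,3S)-3-allyl-2,2-dimethyl-4-methylenecyclohexan-1-ol (OH and allyl cis) | C=CC[C@@H]1C(C)(C)[C@H](O)CCC1=C | intermediate
19 | sodium alkoxide of 18 | C=CC[C@@H]1C(C)(C)[C@H](O[Na])CCC1=C | intermediate
20 | ({[(1R,3S)-3-allyl-2,2-dimethyl-4-methylenecyclohexyl]oxy}methyl)benzene | C=CC[C@@H]1C(C)(C)[C@H](OCc2ccccc2)CCC1=C | intermediate
21 | (4R,6R)-4-allyl-6-(benzyloxy)-5,5-dimethyl-1-oxaspiro[2.5]octane (both spiro epimers) | C=CC[C@@H]1C(C)(C)[C@H](OCc2ccccc2)CCC13CO3 | intermediate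
22 | (2S,4R)-2-allyl-4-(benzyloxy)-3,3-dimethylcyclohexane-1-carbaldehyde (C1 epimers) | C=CC[C@@H]1C(C)(C)[C@H](OCc2ccccc2)CCC1C=O | intermediate
23 | potassium enolate of 22 | C=CC[C@@H]1C(C)(C)[C@H](OCc2ccccc2)CCC1=CO[K] | intermediate
24 | (1S,2R,4R)-2-allyl-4-(benzyloxy)-1,3,3-trimethylcyclohexane-1-carbaldehyde (ring E aldehyde; CHO, allyl and OBn all cis) | C=CC[C@@H]1C(C)(C)[C@H](OCc2ccccc2)CC[C@]1(C)C=O | intermediate
25 | lithium enolate of 14 (C10–OLi, C10=C20) | CO[C@H]1CC[C@@]2(C)[C@H](CC[C@@]3(C)CC(O[Li])=CC[C@H]32)C1(C)C | intermediate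
26 | aldol adduct (C10 ketone, C19–OH, C13 allyl, C15–OBn; 20S,19R, anti) | CO[C@H]1CC[C@@]2(C)[C@H](CC[C@@]3(C)CC(=O)[C@@H](C[C@H]32)[C@@H](O)[C@@]4(C)CC[C@@H](OCc5ccccc5)C(C)(C)[C@H]4CC=C)C1(C)C | intermediate
27 | C19 tert-butyldimethylsilyl ether of 26 | CO[C@H]1CC[C@@]2(C)[C@H](CC[C@@]3(C)CC(=O)[C@@H](C[C@H]32)[C@@H](O[Si](C)(C)C(C)(C)C)[C@@]4(C)CC[C@@H](OCc5ccccc5)C(C)(C)[C@H]4CC=C)C1(C)C | intermediate
28 | seco-D keto aldehyde (C10 ketone, C11 aldehyde, C19–OTBS, C15–OBn) | CO[C@H]1CC[C@@]2(C)[C@H](CC[C@@]3(C)CC(=O)[C@@H](C[C@H]32)[C@@H](O[Si](C)(C)C(C)(C)C)[C@@]4(C)CC[C@@H](OCc5ccccc5)C(C)(C)[C@H]4CC=O)C1(C)C | intermediate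
29 | pentacyclic (10S,11R)-C10,C11-cis-diol (C19–OTBS, C15–OBn) | CO[C@H]1CC[C@@]2(C)[C@H](CC[C@@]3(C)C[C@@]4(O)[C@H](O)C[C@@H]5C(C)(C)[C@H](OCc6ccccc6)CC[C@]5(C)[C@H](O[Si](C)(C)C(C)(C)C)[C@@H]4C[C@H]32)C1(C)C | intermediate
30 | sodium C11 xanthate of 29 | CO[C@H]1CC[C@@]2(C)[C@H](CC[C@@]3(C)C[C@@]4(O)[C@H](OC(=S)[S-])C[C@@H]5C(C)(C)[C@H](OCc6ccccc6)CC[C@]5(C)[C@H](O[Si](C)(C)C(C)(C)C)[C@@H]4C[C@H]32)C1(C)C.[Na+] | intermediate
31 | C11 O-(S-methyl) xanthate of 29 | CO[C@H]1CC[C@@]2(C)[C@H](CC[C@@]3(C)C[C@@]4(O)[C@H](OC(=S)SC)C[C@@H]5C(C)(C)[C@H](OCc6ccccc6)CC[C@]5(C)[C@H](O[Si](C)(C)C(C)(C)C)[C@@H]4C[C@H]32)C1(C)C | intermediate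
32 | C11-deoxy pentacycle (C10–OH, C19–OTBS, C15–OBn) | CO[C@H]1CC[C@@]2(C)[C@H](CC[C@@]3(C)C[C@@]4(O)CC[C@@H]5C(C)(C)[C@H](OCc6ccccc6)CC[C@]5(C)[C@H](O[Si](C)(C)C(C)(C)C)[C@@H]4C[C@H]32)C1(C)C | intermediate
33 | C19 alcohol (C10–OH, C19–OH, C15–OBn) | CO[C@H]1CC[C@@]2(C)[C@H](CC[C@@]3(C)C[C@@]4(O)CC[C@@H]5C(C)(C)[C@H](OCc6ccccc6)CC[C@]5(C)[C@H](O)[C@@H]4C[C@H]32)C1(C)C | intermediate
34 | C15 benzyl ether of the target (C19 ketone, C10–OH) | CO[C@H]1CC[C@@]2(C)[C@H](CC[C@@]3(C)C[C@@]4(O)CC[C@@H]5C(C)(C)[C@H](OCc6ccccc6)CC[C@]5(C)C(=O)[C@@H]4C[C@H]32)C1(C)C | intermediate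
35 | CNP0259231.1 (1S,4R,5S,8S,10S,13R,15R,18S,20R,22R) | CO[C@H]1CC[C@@]2(C)[C@H](CC[C@@]3(C)C[C@@]4(O)CC[C@@H]5C(C)(C)[C@H](O)CC[C@]5(C)C(=O)[C@@H]4C[C@H]32)C1(C)C | target

## Step count and risks

Total step count: 24. Longest linear sequence: 17 steps (steps 1–8, then 16–24); ring E is made in 7 steps (9–15).

Steps most likely to fail:

**Step 7.** Methyl transfer to the hindered ring-fusion carbon C4 may be slow, and capture of the neopentyl C22 enolate may be incomplete, so that the vinyl ketone polymerizes before it is alkylated. The fallback sets out from 9 and comes back at 12. Lithium dimethylcuprate is added to 9 in the presence of TMSCl and the trimethylsilyl enol ether F1 is isolated. It is joined to but-3-en-2-one in a TiCl4-promoted Mukaiyama–Michael addition at −78 °C to give the 1,5-diketone F2. Ring C is then closed with KOH in MeOH, which gives 12.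

**Step 19.** Simple reduction of the aldehyde or intermolecular coupling may outrun closure of the seven-membered ring, or the new bond may form on the wrong face of C10. The fallback sets out from 28 and comes back at 32. The aldehyde of 28 is reduced selectively with NaBH4 at −78 °C to the hydroxy ketone F3. An Appel reaction (I2, PPh3, imidazole) converts it into the primary iodide F4. Ring D is then closed by an intramolecular samarium Barbier reaction (SmI2, HMPA, THF), in which the alkylsamarium adds to the C10 ketone with the same equatorial preference. This gives the C11-deoxy tertiary alcohol 32 directly and makes steps 20 and 21 unnecessary.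

**Step 20.** The neighbouring tertiary alkoxide may attack the new thiocarbonyl group and close a cyclic thionocarbonate, whose radical cleavage would remove the C10 oxygen instead of the C11 oxygen. The fallback sets out from 29 and comes back at 32. The secondary C11 hydroxyl of 29 is oxidized with DMP to the α-hydroxy ketone F5. This is condensed with tosylhydrazide to the tosylhydrazone F6. Reduction with catecholborane followed by NaOAc·3H2O in warm CHCl3 (reductive deoxygenation of a tosylhydrazone) gives 32.

## Further compounds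

F1 | step 7 | trimethylsilyl enol ether of the cis-fused C4-methyl decalone (C8–OSiMe3, C8=C22) | CO[C@H]1CC[C@@]2(C)[C@H](CCC(O[Si](C)(C)C)=C2)C1(C)C
F2 | step 7 | cis-fused C8 ketone bearing a 3-oxobutyl group on C22 (C22 unassigned) | CO[C@H]1CC[C@@]2(C)[C@H](CCC(=O)C2CCC(C)=O)C1(C)C
F3 | step 19 | hydroxy ketone (C10 ketone, C11 primary alcohol, C19–OTBS, C15–OBn) | CO[C@H]1CC[C@@]2(C)[C@H](CC[C@@]3(C)CC(=O)[C@@H](C[C@H]32)[C@@H](O[Si](C)(C)C(C)(C)C)[C@@]4(C)CC[C@@H](OCc5ccccc5)C(C)(C)[C@H]4CCO)C1(C)C
F4 | step 19 | iodo ketone (C10 ketone, C11 primary iodide, C19–OTBS, C15–OBn) | CO[C@H]1CC[C@@]2(C)[C@H](CC[C@@]3(C)CC(=O)[C@@H](C[C@H]32)[C@@H](O[Si](C)(C)C(C)(C)C)[C@@]4(C)CC[C@@H](OCc5ccccc5)C(C)(C)[C@H]4CCI)C1(C)C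
F5 | step 20 | pentacyclic α-hydroxy ketone (C10–OH, C11 ketone, C19–OTBS, C15–OBn) | CO[C@H]1CC[C@@]2(C)[C@H](CC[C@@]3(C)C[C@@]4(O)C(=O)C[C@@H]5C(C)(C)[C@H](OCc6ccccc6)CC[C@]5(C)[C@H](O[Si](C)(C)C(C)(C)C)[C@@H]4C[C@H]32)C1(C)C
F6 | step 20 | C11 tosylhydrazone of F5 | CO[C@H]1CC[C@@]2(C)[C@H](CC[C@@]3(C)C[C@@]4(O)C(=NNS(=O)(=O)c7ccc(C)cc7)C[C@@H]5C(C)(C)[C@H](OCc6ccccc6)CC[C@]5(C)[C@H](O[Si](C)(C)C(C)(C)C)[C@@H]4C[C@H]32)C1(C)C
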